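**Strategy**

Atom labels: C1 allyl bridgehead, C2=C3 enol ether, C4 acetoxy carbon, C5 methoxy bridgehead, C6 aryl carbon, C7 methyl carbon, C8 bridging ketone. The plan cuts C3–C4 and C5–C8, tracing the bicyclo[3.2.1]octenone back to a bicyclo[2.2.2]octenone with C3 on C5 and C8 on C4. One acid-triggered double 1,2-shift contracts ring C1–C7–C6–C5–C4–C8 to cyclopentane C1–C7–C6–C5–C8 and builds enone ring C1–C2–C3–C4–C5–C8. It exploits the C5 methoxy group beside the C4 carbonyl, which stabilises the cation formed when C3 leaves C5. The precursor is the endo-aryl Diels–Alder adduct of a masked ortho-benzoquinone and (E)-isoelemicin, with C8 as dimethyl ketal.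

Key step: step 10

Remark: in all bicyclic compounds the locants C1–C8 are the atom labels above (not always IUPAC locants), Ar is 3,4,5-trimethoxyphenyl, and it is assumed that the separated enantiomers of 13 can be assigned by anomalous-dispersion X-ray or ECD.

**Route**

Step 1
Reactants: 1 2-hydroxy-3,4-dimethoxybenzaldehyde
Product: 2 3,4-dimethoxy-2-(methoxymethoxy)benzaldehyde
Conditions: MOMCl, K2CO3, DMF, 0 °C → rt
Reagents that add atoms: chloromethyl methyl ether, COCCl
Why: Williamson-type O-alkylation of the acidic ortho-hydroxyaldehyde phenoxide gives the MOM acetal, which masks the oxygen that must end up as the free phenol.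

Step 2
Reactants: 2 3,4-dimethoxy-2-(methoxymethoxy)benzaldehyde
Product: 4 3,4-dimethoxy-2-(methoxymethoxy)phenol, via aryl formate 3 (not isolated)
Conditions: mCPBA, CH2Cl2, 0 °C → rt; then K2CO3 (cat.), MeOH, rt
Reagents that add atoms: mCPBA, O=C(OO)c1cccc(Cl)c1
Why: Baeyer–Villiger (Dakin-type) oxidation in which the electron-rich trialkoxyaryl group migrates in preference to hydride gives the aryl formate, which mild methanolysis cleaves while the MOM acetal is untouched.

Step 3
Reactants: 4 3,4-dimethoxy-2-(methoxymethoxy)phenol; 5 allyl bromide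
Product: 6 1-(allyloxy)-3,4-dimethoxy-2-(methoxymethoxy)benzene
Conditions: K2CO3, acetone, reflux
Reagents that add atoms: none
Why: Williamson ether synthesis of the phenoxide with a primary allylic bromide.

Step 4
Reactants: 6 1-(allyloxy)-3,4-dimethoxy-2-(methoxymethoxy)benzene
Product: 7 6-allyl-3,4-dimethoxy-2-(methoxymethoxy)phenol
Conditions: PhNEt2, 190 °C
Reagents that add atoms: none
Why: Aromatic Claisen rearrangement ([3,3] shift, then tautomerisation) delivers the allyl group to the only free ortho carbon, the other ortho position carrying the MOM ether; the basic solvent keeps the acetal intact.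

Step 5
Reactants: 7 6-allyl-3,4-dimethoxy-2-(methoxymethoxy)phenol
Product: 8 1-allyl-2,4,5-trimethoxy-3-(methoxymethoxy)benzene
Conditions: MeI, K2CO3, DMF, rt
Reagents that add atoms: iodomethane, CI
Why: Williamson O-methylation of the hindered phenoxide in a dipolar aprotic solvent; allyl group and acetal are inert to base.

Step 6
Reactants: 8 1-allyl-2,4,5-trimethoxy-3-(methoxymethoxy)benzene
Product: 9 3-allyl-2,5,6-trimethoxyphenol
Conditions: conc. HCl (cat.), MeOH, 45 °C
Reagents that add atoms: none
Why: Acid-catalysed transacetalisation passes the MOM group to methanol and frees the phenol flanked by two methoxy groups; aryl methyl ethers and the allyl group are stable to dilute HCl in methanol.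

Step 7
Reactants: 10 elemicin
Product: 11 (E)-isoelemicin
Conditions: PdCl2(MeCN)2 (5 mol %), toluene, 80 °C
Reagents that add atoms: none
Why: Palladium-catalysed allyl-to-propenyl double-bond migration into conjugation with the arene should give the thermodynamically preferred E alkene.

Step 8
Reactants: 9 3-allyl-2,5,6-trimethoxyphenol; 11 (E)-isoelemicin
Product: 13 racemic endo-aryl bicyclo[2.2.2]octenone cycloadduct, via dienone ketal 12 (not isolated)
Conditions: PhI(OAc)2, MeOH, 0 °C; solvent exchanged for toluene, 11 (5 equiv), 100 °C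
Reagents that add atoms: methanol, CO
Why: Oxidative dearomatisation by the trivalent iodine reagent, with methanol expected to add at the methoxy-bearing ortho carbon next to the allyl group, gives masked ortho-benzoquinone 12, and its inverse-electron-demand Diels–Alder reaction with 11 joins the nucleophilic CHMe carbon to the allyl-bearing diene terminus (C1) and the benzylic carbon to the terminus beside the carbonyl (C5) through an endo transition state with the aryl group under the diene, so C1, C5, C6 and C7 form in one relative configuration with aryl and methyl trans as in the E alkene (racemic).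

Step 9
Reactants: 13 racemic endo-aryl bicyclo[2.2.2]octenone cycloadduct
Product: 14 (1S,5S,6R,7S)-cycloadduct
Conditions: preparative chiral SFC, amylose tris(3,5-dimethylphenylcarbamate) phase, CO2/MeOH
Reagents that add atoms: none
Why: Resolution by chromatography on a chiral stationary phase separates the enantiomers of this rigid, UV-active ketone without chemical change; no stereocentre is made and the wanted antipode is assigned by X-ray or ECD.

Step 10
Reactants: 14 (1S,5S,6R,7S)-cycloadduct
Product: 15 (1S,5S,6R,7S)-1-allyl-3,5,8,8-tetramethoxy-7-methyl-6-(3,4,5-trimethoxyphenyl)bicyclo[3.2.1]oct-2-en-4-one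
Conditions: BF3·OEt2 (2 equiv), 4 Å MS, CH2Cl2, −40 → 0 °C; aq. NaHCO3 quench
Reagents that add atoms: none
Why: BF3 binds the C4 carbonyl, the alkenyl carbon C3 shifts from C5 to C4 with lone-pair push from the C5 methoxy group to leave an oxocarbenium ion at C5, and the ketal carbon C8 then shifts from C4 to C5 (pinacol-type return), which restores the C4 carbonyl in conjugation with C2=C3. The closest known reaction type is the acid-promoted 1,2-acyl shift of 1-methoxybicyclo[2.2.2]oct-5-en-2-ones to bicyclo[3.2.1]oct-3-en-2-ones. Neither ring closes by an end-on cyclisation: both arise by suprafacial 1,2-shifts through three-centre transition states, the cyclopentane C1–C7–C6–C5–C8 by contraction of ring C1–C7–C6–C5–C4–C8 when C8 bonds to C5, and the enone ring C1–C2–C3–C4–C5–C8 by the exchange of C3 and C8 across C4–C5. No stereocentre is created: C1, C6 and C7 keep all their bonds, and C5 can take only the configuration dictated by the C1–C8 and C6–C7 tethers, so the endo-aryl, exo-methyl array of 14 is carried over. The step needs C3 to migrate rather than benzylic C6 and the C8 ketal to stay un-ionised; an sp2 carbon migrates more readily and only its shift ends in a conjugated enone, while a cation at C8 would lie next to the C4 carbonyl and is disfavoured. Low temperature and a bicarbonate quench limit heterolysis of the C5–C6 bond and hydrolysis of the enol ether.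

Step 11
Reactants: 15 (1S,5S,6R,7S)-1-allyl-3,5,8,8-tetramethoxy-7-methyl-6-(3,4,5-trimethoxyphenyl)bicyclo[3.2.1]oct-2-en-4-one
Product: 16 (1S,5R,6R,7S)-1-allyl-3,5-dimethoxy-7-methyl-6-(3,4,5-trimethoxyphenyl)bicyclo[3.2.1]oct-2-ene-4,8-dione
Conditions: 2 M aq. HCl, THF, 40 °C
Reagents that add atoms: water, O
Why: Acid-catalysed ketal hydrolysis through the C8 oxocarbenium ion is done at this stage because the C3 methoxy group is still part of an α-methoxy enone and resists protonation at C2, whereas after reduction it would be an acid-labile enol ether.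

Step 12
Reactants: 16 (1S,5R,6R,7S)-1-allyl-3,5-dimethoxy-7-methyl-6-(3,4,5-trimethoxyphenyl)bicyclo[3.2.1]oct-2-ene-4,8-dione
Product: 17 (1S,4R,5S,6R,7S)-1-allyl-4-hydroxy-3,5-dimethoxy-7-methyl-6-(3,4,5-trimethoxyphenyl)bicyclo[3.2.1]oct-2-en-8-one
Conditions: NaBH4, CeCl3·7H2O, MeOH, −78 °C; aq. NaHCO3 work-up
Reagents that add atoms: none
Why: Luche 1,2-reduction should take the cerium-activated enone carbonyl C4 in preference to the C8 ketone, which is shielded by two quaternary bridgeheads and the exo methyl group, and hydride should enter from the face syn to the C8 bridge, anti to the endo aryl group on C6, which sets C4 as R with the hydroxyl on the aryl side.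

Step 13
Reactants: 17 (1S,4R,5S,6R,7S)-1-allyl-4-hydroxy-3,5-dimethoxy-7-methyl-6-(3,4,5-trimethoxyphenyl)bicyclo[3.2.1]oct-2-en-8-one
Product: 18 (1S,4R,5S,6R,7S)-1-allyl-3,5-dimethoxy-7-methyl-8-oxo-6-(3,4,5-trimethoxyphenyl)bicyclo[3.2.1]oct-2-en-4-yl acetate (CNP0181407.1)
Conditions: Ac2O, pyridine, DMAP (cat.), CH2Cl2, rt
Reagents that add atoms: acetic anhydride, CC(=O)OC(C)=O
Why: DMAP-catalysed acylation of the secondary allylic alcohol under basic conditions keeps the C2=C3 enol ether and the C4 configuration intact.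

**Compound list**

1 | 2-hydroxy-3,4-dimethoxybenzaldehyde | COc1ccc(C=O)c(O)c1OC | starting material
2 | 3,4-dimethoxy-2-(methoxymethoxy)benzaldehyde | COCOc1c(C=O)ccc(OC)c1OC | intermediate
3 | 3,4-dimethoxy-2-(methoxymethoxy)phenyl formate | COCOc1c(OC=O)ccc(OC)c1OC | intermediate (not isolated)
4 | 3,4-dimethoxy-2-(methoxymethoxy)phenol | COCOc1c(O)ccc(OC)c1OC | intermediate
5 | allyl bromide (3-bromoprop-1-ene) | C=CCBr | starting material
6 | 1-(allyloxy)-3,4-dimethoxy-2-(methoxymethoxy)benzene | C=CCOc1ccc(OC)c(OC)c1OCOC | intermediate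
7 | 6-allyl-3,4-dimethoxy-2-(methoxymethoxy)phenol | C=CCc1cc(OC)c(OC)c(OCOC)c1O | intermediate
8 | 1-allyl-2,4,5-trimethoxy-3-(methoxymethoxy)benzene | C=CCc1cc(OC)c(OC)c(OCOC)c1OC | intermediate
9 | 3-allyl-2,5,6-trimethoxyphenol | C=CCc1cc(OC)c(OC)c(O)c1OC | intermediate
10 | elemicin (5-allyl-1,2,3-trimethoxybenzene) | C=CCc1cc(OC)c(OC)c(OC)c1 | starting material
11 | (E)-isoelemicin ((E)-1,2,3-trimethoxy-5-(prop-1-en-1-yl)benzene) | C/C=C/c1cc(OC)c(OC)c(OC)c1 | intermediate
12 | 5-allyl-2,3,6,6-tetramethoxycyclohexa-2,4-dien-1-one (masked ortho-benzoquinone) | C=CCC1=CC(OC)=C(OC)C(=O)C1(OC)OC | intermediate (not isolated)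
13 | racemic cycloadduct, (1S*,5S*,6R*,7S*): bicyclo[2.2.2]oct-2-ene with bridgeheads C1 (allyl) and C5 (OMe), bridges C2=C3 (OMe on C3), C4(=O)–C8(OMe)2 and C6(Ar, syn to C2=C3)–C7(Me, syn to C8); both enantiomers | C=CC[C@]12C=C(OC)[C@](OC)(C(=O)C1(OC)OC)[C@@H](c1cc(OC)c(OC)c(OC)c1)[C@@H]2C.C=CC[C@@]12C=C(OC)[C@@](OC)(C(=O)C1(OC)OC)[C@H](c1cc(OC)c(OC)c(OC)c1)[C@H]2C | intermediate
14 | (1S,5S,6R,7S)-cycloadduct: single enantiomer of 13, same constitution, aryl endo (syn to C2=C3), methyl exo (syn to C8) | C=CC[C@]12C=C(OC)[C@](OC)(C(=O)C1(OC)OC)[C@@H](c1cc(OC)c(OC)c(OC)c1)[C@@H]2C | intermediate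
15 | (1S,5S,6R,7S)-1-allyl-3,5,8,8-tetramethoxy-7-methyl-6-(3,4,5-trimethoxyphenyl)bicyclo[3.2.1]oct-2-en-4-one (aryl endo, methyl exo) | C=CC[C@]12C=C(OC)C(=O)[C@](OC)(C1(OC)OC)[C@@H](c1cc(OC)c(OC)c(OC)c1)[C@@H]2C | intermediate
16 | (1S,5R,6R,7S)-1-allyl-3,5-dimethoxy-7-methyl-6-(3,4,5-trimethoxyphenyl)bicyclo[3.2.1]oct-2-ene-4,8-dione | C=CC[C@]12C=C(OC)C(=O)[C@](OC)(C1=O)[C@@H](c1cc(OC)c(OC)c(OC)c1)[C@@H]2C | intermediate
17 | (1S,4R,5S,6R,7S)-1-allyl-4-hydroxy-3,5-dimethoxy-7-methyl-6-(3,4,5-trimethoxyphenyl)bicyclo[3.2.1]oct-2-en-8-one (hydroxyl on the aryl side) | C=CC[C@]12C=C(OC)[C@@H](O)[C@](OC)(C1=O)[C@@H](c1cc(OC)c(OC)c(OC)c1)[C@@H]2C | intermediate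
18 | (1S,4R,5S,6R,7S)-1-allyl-3,5-dimethoxy-7-methyl-8-oxo-6-(3,4,5-trimethoxyphenyl)bicyclo[3.2.1]oct-2-en-4-yl acetate | C=CC[C@]12C=C(OC)[C@@H](OC(C)=O)[C@](OC)(C1=O)[C@@H](c1cc(OC)c(OC)c(OC)c1)[C@@H]2C | target

**Step count and risks**

Total step count: 13. Longest linear sequence: 12 steps (steps 1–6 and 8–13); step 7 is the one-step branch.

Steps most likely to fail:

1. Step 10. The Lewis acid may ionise the C8 ketal, the benzylic carbon C6 may shift in place of C3, or the C5–C6 bond of the product may heterolyse toward a hydrobenzofuran skeleton. Fallback, setting out from 14 and coming back at 16: the order of unmasking and rearrangement is reversed so that the second migrating group is an acyl carbon, the variant for which the acid-promoted 1,2-acyl shift is established. Aqueous TFA (or HClO4 in wet MeCN) should take the C8 ketal of 14 to the bicyclo[2.2.2]octene-4,8-dione F1. Brief treatment of F1 with TfOH in CH2Cl2 at low temperature (or p-TsOH in hot toluene) should then give 16 by the C3 shift and acyl return shift, which makes step 11 unnecessary.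

2. Step 8. Methanol may add to the other methoxy-bearing ortho carbon of 9, the dienone may decay or dimerise before the electron-rich alkene traps it, or exo and regioisomeric adducts may form. Fallback, setting out from 5 and 11 and coming back at 16: the masked ortho-quinone is avoided by a cationic [5+2] cycloaddition of a para-quinone monoketal.
   - Purchased 2,3,4-trimethoxyphenol F2 is O-allylated with 5 (K2CO3, acetone) to 1-(allyloxy)-2,3,4-trimethoxybenzene F3.
   - Claisen rearrangement (PhNEt2, 190 °C) gives 6-allyl-2,3,4-trimethoxyphenol F4.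
   - PhI(OAc)2 in methanol, which here should add methanol para to the hydroxyl, gives 6-allyl-2,3,4,4-tetramethoxycyclohexa-2,5-dien-1-one F5.
   - Ionisation of F5 with TMSOTf in CH2Cl2 at −78 °C in the presence of 11 should join the CHMe carbon to the allyl-bearing terminus and the benzylic carbon to the methoxy-bearing terminus beside the carbonyl, aryl endo. Loss of the O-methyl group from the resulting oxocarbenium ion on aqueous work-up then gives racemic dione F6.
   - Chiral SFC as in step 9 delivers 16, and steps 9–11 are skipped. The pairing of the termini follows the parent reaction without the second methoxy group and is the point to verify first.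

3. Step 12. Hydride may also attack the C8 ketone, or enter from the aryl face. Fallback, setting out from 16 and coming back at 18: excess NaBH4 with CeCl3·7H2O in MeOH at 0 °C should reduce both carbonyl groups to diol F7. The allylic C4 hydroxyl, the less hindered of the two, is acetylated selectively (Ac2O, pyridine, 0 °C) to hydroxy acetate F8. Dess–Martin periodinane buffered with NaHCO3 then re-oxidises the C8 carbinol to give 18.

**Further compounds**

F1 | step 10 | C8 ketone analogue of 14: bicyclo[2.2.2]oct-2-ene-4,8-dione with the configuration of 14 | C=CC[C@]12C=C(OC)[C@](OC)(C(=O)C1=O)[C@@H](c1cc(OC)c(OC)c(OC)c1)[C@@H]2C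
F2 | step 8 | 2,3,4-trimethoxyphenol (purchased) | COc1ccc(O)c(OC)c1OC
F3 | step 8 | 1-(allyloxy)-2,3,4-trimethoxybenzene | C=CCOc1ccc(OC)c(OC)c1OC
F4 | step 8 | 6-allyl-2,3,4-trimethoxyphenol | C=CCc1cc(OC)c(OC)c(OC)c1O
F5 | step 8 | 6-allyl-2,3,4,4-tetramethoxycyclohexa-2,5-dien-1-one | C=CCC1=CC(OC)(OC)C(OC)=C(OC)C1=O
F6 | step 8 | racemic 16 (both enantiomers) | C=CC[C@]12C=C(OC)C(=O)[C@](OC)(C1=O)[C@@H](c1cc(OC)c(OC)c(OC)c1)[C@@H]2C.C=CC[C@@]12C=C(OC)C(=O)[C@@](OC)(C1=O)[C@H](c1cc(OC)c(OC)c(OC)c1)[C@H]2C
F7 | step 12 | C4,C8-diol from 16 (C4 as in 17; C8 epimer as formed, either serves) | C=CC[C@]12C=C(OC)[C@@H](O)[C@](OC)(C1O)[C@@H](c1cc(OC)c(OC)c(OC)c1)[C@@H]2C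
F8 | step 12 | C4 acetate of F7 with free C8 hydroxyl | C=CC[C@]12C=C(OC)[C@@H](OC(C)=O)[C@](OC)(C1O)[C@@H](c1cc(OC)c(OC)c(OC)c1)[C@@H]2C
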